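Ring A is built, not etherified. Its pentasubstituted pattern (C1 carboxyl, C2 OH, C4 OMe, C5 aryloxy, C6 pentyl) is the footprint of a 1,3-dioxygenated vinylketene acetal joined to a 2-alkynoate. The ring B phenol is therefore O-alkylated with a γ-chloro-β-methoxycrotonate and the ester converted into silyl diene 11, which carries ring B on the oxygen of its nucleophilic terminus. Heating 11 with benzyl oct-2-ynoate 13 forms C5–C6 and C1–C2 in one operation and closes ring A with every substituent in place. Only ketal hydrolysis and hydrogenolysis remain.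

Key step: step 8

Remarks on the chemistry:
- Ring A is numbered C1 (carboxyl-bearing), C2 (OH), C3 (H), C4 (OMe), C5 (O-aryl), C6 (pentyl) throughout.
- 1,2-Epoxybutane is used as the racemate, so alcohol 5 is racemic; its carbinol centre is oxidised away in step 3, and the target has no stereocentre.
- Diene 11 is drawn (1Z,3Z), with the aryloxy group pointing outward; both double bonds end up in the arene, so the geometry has no stereochemical consequence.

Step 1
Reactants: 1 methyl orsellinate (methyl 2,4-dihydroxy-6-methylbenzoate)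
Product: 2 methyl 4-(benzyloxy)-2-hydroxy-6-methylbenzoate
Conditions: BnBr (1.05 equiv), K2CO3, acetone, reflux
Reagents that add atoms: benzyl bromide, BrCc1ccccc1
Why: Williamson ether synthesis in which the 2-OH, locked in a hydrogen bond to the ester carbonyl and less acidic, stays free while the 4-OH is alkylated by one equivalent of benzyl bromide.

Step 2
Reactants: 2 methyl 4-(benzyloxy)-2-hydroxy-6-methylbenzoate; 3 1,2-epoxybutane (racemate)
Product: 5 methyl 4-(benzyloxy)-2-hydroxy-6-(3-hydroxypentyl)benzoate (racemate), via dilithium dianion 4 (not isolated)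
Conditions: LDA (2.3 equiv), THF, −78 °C; then 3 (1.5 equiv), −78 °C → rt; 1 M aq. HCl
Reagents that add atoms: none
Why: Lateral (benzylic) lithiation of the o-toluate as its phenoxide dianion followed by SN2 ring opening of the terminal epoxide at its CH2 carbon; the phenoxide shields the ester from self-condensation, and the new carbinol centre is formed without control and removed in step 3.

Step 3
Reactants: 5 methyl 4-(benzyloxy)-2-hydroxy-6-(3-hydroxypentyl)benzoate (racemate)
Product: 6 methyl 4-(benzyloxy)-2-hydroxy-6-(3-oxopentyl)benzoate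
Conditions: Dess–Martin periodinane (1.2 equiv), CH2Cl2, rt
Reagents that add atoms: none
Why: Dess–Martin oxidation of a secondary alcohol to the ketone under mild conditions that the benzyl ether, the ester and the chelated, ester-deactivated phenol should tolerate.

Step 4
Reactants: 6 methyl 4-(benzyloxy)-2-hydroxy-6-(3-oxopentyl)benzoate
Product: 7 methyl 4-(benzyloxy)-2-hydroxy-6-[2-(2-ethyl-1,3-dioxolan-2-yl)ethyl]benzoate
Conditions: ethylene glycol (5 equiv), TsOH·H2O (cat.), toluene, reflux, Dean–Stark
Reagents that add atoms: ethylene glycol, OCCO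
Why: Acid-catalysed ketalisation driven by azeotropic removal of water, which masks the enolisable ethyl ketone before the strong base of step 6; the 2,6-disubstituted methyl benzoate is too hindered to transesterify.

Step 5
Reactants: 7 methyl 4-(benzyloxy)-2-hydroxy-6-[2-(2-ethyl-1,3-dioxolan-2-yl)ethyl]benzoate; 8 methyl (E)-4-chloro-3-methoxybut-2-enoate
Product: 9 methyl 4-(benzyloxy)-2-{[(2E)-2,4-dimethoxy-4-oxobut-2-en-1-yl]oxy}-6-[2-(2-ethyl-1,3-dioxolan-2-yl)ethyl]benzoate
Conditions: K2CO3, NaI (cat.), DMF, 50 °C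
Reagents that add atoms: none
Why: Williamson-type SN2 displacement of the primary allylic chloride by the phenoxide with Finkelstein assistance by iodide, so the diaryl ether oxygen is attached at an sp3 carbon and the enol ether geometry is untouched.

Step 6
Reactants: 9 methyl 4-(benzyloxy)-2-{[(2E)-2,4-dimethoxy-4-oxobut-2-en-1-yl]oxy}-6-[2-(2-ethyl-1,3-dioxolan-2-yl)ethyl]benzoate
Product: 11 methyl 4-(benzyloxy)-2-{[(1Z,3Z)-2,4-dimethoxy-4-(trimethylsilyloxy)buta-1,3-dien-1-yl]oxy}-6-[2-(2-ethyl-1,3-dioxolan-2-yl)ethyl]benzoate, via lithium dienolate 10 (not isolated)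
Conditions: TMSCl (2 equiv), THF, −78 °C, LDA (1.1 equiv) added slowly (in situ quench); −78 → 0 °C; evaporation, pentane, filtration; used crude
Reagents that add atoms: chlorotrimethylsilane, C[Si](C)(C)Cl
Why: γ-Deprotonation of a β-alkoxy enoate to its extended enolate and O-silylation, the standard preparation of vinylketene acetals; the γ-CH2 lies syn to the ester carbonyl and is the most acidic C–H, and the in situ trap keeps the dienolate too short-lived to attack the ring B ester or to equilibrate with the benzylic position.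

Step 7
Reactants: 12 oct-2-ynoic acid
Product: 13 benzyl oct-2-ynoate
Conditions: BnBr (1.1 equiv), K2CO3, DMF, rt
Reagents that add atoms: benzyl bromide, BrCc1ccccc1
Why: SN2 O-alkylation of the carboxylate, which gives the ring A carboxyl an ester that can later be removed by neutral hydrogenolysis while the ring B methyl ester stays.

Step 8
Reactants: 11 methyl 4-(benzyloxy)-2-{[(1Z,3Z)-2,4-dimethoxy-4-(trimethylsilyloxy)buta-1,3-dien-1-yl]oxy}-6-[2-(2-ethyl-1,3-dioxolan-2-yl)ethyl]benzoate; 13 benzyl oct-2-ynoate (3 equiv)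
Product: 15 benzyl 5-{5-(benzyloxy)-3-[2-(2-ethyl-1,3-dioxolan-2-yl)ethyl]-2-(methoxycarbonyl)phenoxy}-2-hydroxy-4-methoxy-6-pentylbenzoate, via silyl methyl ketal cycloadduct 14 (not isolated)
Conditions: toluene, 110 °C, sealed tube, Ar; then SiO2, CH2Cl2, rt
Reagents that add atoms: none
Why: The electron-rich diene 11 and the electron-poor alkyne 13 combine in a concerted but asynchronous, normal-electron-demand Diels–Alder reaction in which bonding between the aryloxy-bearing diene terminus (future C5) and the ynoate β-carbon (future C6) runs ahead of bonding between the ketene acetal carbon (future C2) and the α-carbon (future C1). The cyclohexa-1,4-diene 14 then expels methoxytrimethylsilane from its mixed silyl methyl ketal carbon and the C5 hydrogen passes to the C2 oxygen to give the benzene ring; the closest known reaction type is the cycloaddition–aromatisation of 1,3-dialkoxy-1-silyloxybutadienes with 2-alkynoates to 2-hydroxy-4-methoxy-6-alkylbenzoates. Ring A is closed as a six-membered carbocycle by the intermolecular [4+2] addition itself, four carbons coming from the diene and two from the alkyne, so no chain cyclisation is involved. No stereocentre remains, because the two sp3 carbons of 14 are both lost on aromatisation. The step needs a single orientation, ester at C1 beside the new C2 hydroxyl, and this is secured by the two oxygen donors on the ketene acetal carbon and the methoxy group on the internal diene carbon (future C4), which place the largest HOMO coefficient on the aryloxy-bearing terminus and outweigh the weak opposing donation of the aryloxy oxygen, while the ester makes the alkyne β-carbon the electrophilic end. The outward aryloxy group and the linear alkyne keep the hindered C5–C6 bond formation sterically accessible.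

Step 9
Reactants: 15 benzyl 5-{5-(benzyloxy)-3-[2-(2-ethyl-1,3-dioxolan-2-yl)ethyl]-2-(methoxycarbonyl)phenoxy}-2-hydroxy-4-methoxy-6-pentylbenzoate
Product: 16 benzyl 5-[5-(benzyloxy)-2-(methoxycarbonyl)-3-(3-oxopentyl)phenoxy]-2-hydroxy-4-methoxy-6-pentylbenzoate
Conditions: 1 M aq. HCl, THF, rt
Reagents that add atoms: water, O
Why: Acid-catalysed hydrolysis of the dioxolane, carried out while the ring A carboxyl is still a benzyl ester so that the decarboxylation-prone salicylic acid never meets acid; esters and ethers are inert at room temperature.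

Step 10
Reactants: 16 benzyl 5-[5-(benzyloxy)-2-(methoxycarbonyl)-3-(3-oxopentyl)phenoxy]-2-hydroxy-4-methoxy-6-pentylbenzoate
Product: 17 epiphorellic acid 2 (2-hydroxy-5-[5-hydroxy-2-(methoxycarbonyl)-3-(3-oxopentyl)phenoxy]-4-methoxy-6-pentylbenzoic acid)
Conditions: H2 (1 atm), Pd/C (10%), EtOAc, rt; evaporation below 30 °C
Reagents that add atoms: none
Why: Palladium-catalysed hydrogenolysis cleaves the benzyl ether of ring B and the benzyl ester of ring A together under neutral conditions that leave the dialkyl ketone, the methyl ester and the diaryl ether alone.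

Compound list
1 | methyl orsellinate (methyl 2,4-dihydroxy-6-methylbenzoate) | COC(=O)c1c(C)cc(O)cc1O | starting material
2 | methyl 4-(benzyloxy)-2-hydroxy-6-methylbenzoate | COC(=O)c1c(C)cc(OCc2ccccc2)cc1O | intermediate
3 | 1,2-epoxybutane (2-ethyloxirane, racemate) | CCC1CO1 | starting material
4 | dilithium dianion of 2 (phenoxide and benzylic carbanion; not isolated) | [Li+].[Li+].[CH2-]c1cc(OCc2ccccc2)cc([O-])c1C(=O)OC | intermediate
5 | methyl 4-(benzyloxy)-2-hydroxy-6-(3-hydroxypentyl)benzoate (racemate) | CCC(O)CCc1cc(OCc2ccccc2)cc(O)c1C(=O)OC | intermediate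
6 | methyl 4-(benzyloxy)-2-hydroxy-6-(3-oxopentyl)benzoate | CCC(=O)CCc1cc(OCc2ccccc2)cc(O)c1C(=O)OC | intermediate
7 | methyl 4-(benzyloxy)-2-hydroxy-6-[2-(2-ethyl-1,3-dioxolan-2-yl)ethyl]benzoate | CCC1(CCc2cc(OCc3ccccc3)cc(O)c2C(=O)OC)OCCO1 | intermediate
8 | methyl (E)-4-chloro-3-methoxybut-2-enoate | CO/C(CCl)=C/C(=O)OC | starting material
9 | methyl 4-(benzyloxy)-2-{[(2E)-2,4-dimethoxy-4-oxobut-2-en-1-yl]oxy}-6-[2-(2-ethyl-1,3-dioxolan-2-yl)ethyl]benzoate | CO/C(COc1cc(OCc2ccccc2)cc(CCC2(CC)OCCO2)c1C(=O)OC)=C/C(=O)OC | intermediate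
10 | lithium dienolate of 9 (γ-deprotonated; lithium 1,3-dimethoxy-4-aryloxybuta-1,3-dien-1-olate, aryl = ring B; not isolated) | [Li+].CO/C([O-])=C/C(OC)=C/Oc1cc(OCc2ccccc2)cc(CCC2(CC)OCCO2)c1C(=O)OC | intermediate
11 | methyl 4-(benzyloxy)-2-{[(1Z,3Z)-2,4-dimethoxy-4-(trimethylsilyloxy)buta-1,3-dien-1-yl]oxy}-6-[2-(2-ethyl-1,3-dioxolan-2-yl)ethyl]benzoate | CO/C(O[Si](C)(C)C)=C/C(OC)=C/Oc1cc(OCc2ccccc2)cc(CCC2(CC)OCCO2)c1C(=O)OC | intermediate
12 | oct-2-ynoic acid | CCCCCC#CC(=O)O | starting material
13 | benzyl oct-2-ynoate | CCCCCC#CC(=O)OCc1ccccc1 | intermediate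
14 | benzyl 3-{5-(benzyloxy)-3-[2-(2-ethyl-1,3-dioxolan-2-yl)ethyl]-2-(methoxycarbonyl)phenoxy}-4,6-dimethoxy-2-pentyl-6-(trimethylsilyloxy)cyclohexa-1,4-diene-1-carboxylate (diastereomer mixture; not isolated) | CCCCCC1=C(C(=O)OCc2ccccc2)C(OC)(O[Si](C)(C)C)C=C(OC)C1Oc1cc(OCc2ccccc2)cc(CCC2(CC)OCCO2)c1C(=O)OC | intermediate
15 | benzyl 5-{5-(benzyloxy)-3-[2-(2-ethyl-1,3-dioxolan-2-yl)ethyl]-2-(methoxycarbonyl)phenoxy}-2-hydroxy-4-methoxy-6-pentylbenzoate | CCCCCc1c(Oc2cc(OCc3ccccc3)cc(CCC3(CC)OCCO3)c2C(=O)OC)c(OC)cc(O)c1C(=O)OCc1ccccc1 | intermediate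
16 | benzyl 5-[5-(benzyloxy)-2-(methoxycarbonyl)-3-(3-oxopentyl)phenoxy]-2-hydroxy-4-methoxy-6-pentylbenzoate | CCCCCc1c(Oc2cc(OCc3ccccc3)cc(CCC(=O)CC)c2C(=O)OC)c(OC)cc(O)c1C(=O)OCc1ccccc1 | intermediate
17 | epiphorellic acid 2 (2-hydroxy-5-[5-hydroxy-2-(methoxycarbonyl)-3-(3-oxopentyl)phenoxy]-4-methoxy-6-pentylbenzoic acid) | CCCCCc1c(Oc2cc(O)cc(CCC(=O)CC)c2C(=O)OC)c(OC)cc(O)c1C(=O)O | target

Total step count: 10. Longest linear sequence: 9 steps (steps 1–6, then 8–10); step 7 is the one-step side branch.

Steps most likely to fail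

1. Step 8. The cycloaddition onto the β-alkyl ynoate may be slower than thermal desilylation or isomerisation of the ketene acetal, so that the diene is used up without ring formation. The fallback sets out from 11 and uses the far more electrophilic, commercial oct-2-ynal as the two-carbon partner in toluene at 20–60 °C. With the same orientation this should pass through the silyl methyl ketal cycloadduct benzaldehyde F1 (not isolated) and give 5-{5-(benzyloxy)-3-[2-(2-ethyl-1,3-dioxolan-2-yl)ethyl]-2-(methoxycarbonyl)phenoxy}-2-hydroxy-4-methoxy-6-pentylbenzaldehyde F2. Pinnick oxidation (NaClO2, NaH2PO4, 2-methylbut-2-ene, t-BuOH/H2O) should give the corresponding benzoic acid F3. Carboxylate-selective benzylation (BnBr, KHCO3, DMF, rt) then comes back to the route at 15.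

2. Step 2. The dianion may open the epoxide only sluggishly, which leaves time for proton transfer or ester self-condensation, and the alkoxide formed may lactonise onto the ester. The fallback sets out from 2 (through dianion 4) and alkylates with the much more reactive allylic halide 2-(bromomethyl)but-1-ene (THF, −78 °C). This should give methyl 4-(benzyloxy)-2-hydroxy-6-(3-methylidenepentyl)benzoate F4. Lemieux–Johnson cleavage of its 1,1-disubstituted alkene (OsO4 cat., NaIO4, 2,6-lutidine, dioxane/H2O) comes back to the route at ketone 6, so step 3 is bypassed as well.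

3. Step 6. The amide base may also metalate the benzylic CH2 ortho to the ring B ester. The dienolate may instead close through its γ-carbon onto that ester (five-membered Claisen-type cyclisation) or be silylated on carbon. The trimethylsilyl ketene acetal may also hydrolyse on handling. The fallback sets out from 9 and uses soft enolisation without a strong base (TBSOTf, Et3N, Et2O, 0 °C → rt), so no free dienolate exists. It should give the more robust methyl 4-(benzyloxy)-2-{[(1Z,3Z)-4-(tert-butyldimethylsilyloxy)-2,4-dimethoxybuta-1,3-dien-1-yl]oxy}-6-[2-(2-ethyl-1,3-dioxolan-2-yl)ethyl]benzoate F5. Heated with 13 as in step 8, this should pass through the tert-butyldimethylsilyl methyl ketal cycloadduct F6 (not isolated), lose tert-butyl(methoxy)dimethylsilane and come back to the route at 15.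

Further compounds
F1 | step 8 | methyl 4-(benzyloxy)-2-{[6-formyl-2,4-dimethoxy-5-pentyl-4-(trimethylsilyloxy)cyclohexa-2,5-dien-1-yl]oxy}-6-[2-(2-ethyl-1,3-dioxolan-2-yl)ethyl]benzoate (diastereomer mixture, not isolated) | CCCCCC1=C(C=O)C(OC)(O[Si](C)(C)C)C=C(OC)C1Oc1cc(OCc2ccccc2)cc(CCC2(CC)OCCO2)c1C(=O)OC
F2 | step 8 | 5-{5-(benzyloxy)-3-[2-(2-ethyl-1,3-dioxolan-2-yl)ethyl]-2-(methoxycarbonyl)phenoxy}-2-hydroxy-4-methoxy-6-pentylbenzaldehyde | CCCCCc1c(Oc2cc(OCc3ccccc3)cc(CCC3(CC)OCCO3)c2C(=O)OC)c(OC)cc(O)c1C=O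
F3 | step 8 | 5-{5-(benzyloxy)-3-[2-(2-ethyl-1,3-dioxolan-2-yl)ethyl]-2-(methoxycarbonyl)phenoxy}-2-hydroxy-4-methoxy-6-pentylbenzoic acid | CCCCCc1c(Oc2cc(OCc3ccccc3)cc(CCC3(CC)OCCO3)c2C(=O)OC)c(OC)cc(O)c1C(=O)O
F4 | step 2 | methyl 4-(benzyloxy)-2-hydroxy-6-(3-methylidenepentyl)benzoate | CCC(=C)CCc1cc(OCc2ccccc2)cc(O)c1C(=O)OC
F5 | step 6 | methyl 4-(benzyloxy)-2-{[(1Z,3Z)-4-(tert-butyldimethylsilyloxy)-2,4-dimethoxybuta-1,3-dien-1-yl]oxy}-6-[2-(2-ethyl-1,3-dioxolan-2-yl)ethyl]benzoate | CO/C(O[Si](C)(C)C(C)(C)C)=C/C(OC)=C/Oc1cc(OCc2ccccc2)cc(CCC2(CC)OCCO2)c1C(=O)OC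
F6 | step 6 | benzyl 3-{5-(benzyloxy)-3-[2-(2-ethyl-1,3-dioxolan-2-yl)ethyl]-2-(methoxycarbonyl)phenoxy}-6-(tert-butyldimethylsilyloxy)-4,6-dimethoxy-2-pentylcyclohexa-1,4-diene-1-carboxylate (diastereomer mixture, not isolated) | CCCCCC1=C(C(=O)OCc2ccccc2)C(OC)(O[Si](C)(C)C(C)(C)C)C=C(OC)C1Oc1cc(OCc2ccccc2)cc(CCC2(CC)OCCO2)c1C(=O)OC
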